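## Structural features

The target is a germacrane-type sesquiterpene lactone. Its core is a cyclodeca-1(10),4-diene carbocycle (C1–C10) with an α-methylene-γ-butyrolactone (O, C8, C7, C11, C12, exocyclic C11=C13) trans-fused across C7–C8. C10 carries the C14 methyl, C4 the C15 hydroxymethyl, and the C6 oxygen is esterified with (E)-4-hydroxy-2-methylbut-2-enoic acid. The C1=C10 bond is E. In the C4=C5 bond C3 and C6 are cis in the ring and C15 is trans to C6, which is E by the CIP rules only because C15 is oxygenated. The three stereocentres C6 (R), C7 (R) and C8 (S) are contiguous: the C6 and C8 oxygens lie on one face of the ring and the C11 branch on the other, so H7 and H8 are trans. Fragile groups are the α-methylene lactone (a Michael acceptor), two primary allylic alcohols, an allylic ester in a 1,3-relationship to the C8 oxygen (acyl migration whenever C8–OH is free), and the cyclodeca-1,5-diene itself (transannular cyclisation in acid, Cope shift on heating). The real difficulty is the ten-membered ring, with two trisubstituted ring olefins of different geometry and the C6/C7/C8 triad. The key step uses the fact that C6 is a carbinol carbon bonded to the C4=C5 olefin and to C7, and that C7 carries the C11=C13 exo-methylene. This homoallylic alcohol array is the retron of a [2,3]-Wittig shift, so the C6 oxygen can be tied back to C13 and the carbocycle opened to an unstrained thirteen-membered diallylic ether.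

## Logic of the disconnections

**35 to 34.** Only the two O–Si bonds (C15 oxygen and side-chain oxygen) are cut. Both primary allylic hydroxyls must stay masked while C12 is oxidised, and two identical silyl ethers fall in one step. The forward step needs a fluoride source that is not basic, because of the methylene lactone and the allylic ester.

**34 to 31.** The lactone bond between the C8 oxygen and C12 is cut and C12 is lowered to the alcohol level. The methylene lactone then exists only in the last two steps. The demand is an oxidant that touches one primary allylic alcohol only, which is why C15 and the side-chain hydroxyl are silylated and C6 is already acylated.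

**31 to 30.** The two O–benzyl bonds at O8 and O12 are cut. Both lactone partners are released in one oxidative step that is orthogonal to silyl ethers. A silyl ether at C8 would have to be removed while two primary silyl ethers survive, the wrong order of lability, so C8 is carried as a 4-methoxybenzyl ether from the start.

**30 to 25 and 28.** The acyl–O6 bond is cut. The side chain 28 goes back through 27 to 26 by cutting its olefin (a stabilised-ylide olefination). The forward acylation meets a hindered secondary allylic alcohol, so C15–OH must be blocked first.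

**25 to 24 to 23.** No skeletal bond is cut; C15 returns from silyl ether through alcohol to ethyl ester. The ester is needed only up to the ring contraction, where it is the activating group. The demands are a clean 1,2-reduction and discrimination of a primary from a secondary allylic hydroxyl.

**23 to 21.** This is the strategic cut: the C6–C7 bond is broken and O6 is joined to C13. A ten-membered carbocycle with three stereocentres becomes a thirteen-membered ether with one. The forward step must generate the carbanion at C6 and not at C13 (hence the C15 ester), must find C13 trans to C8 on the C7=C11 bond, and must take its facial bias from the C8 alkoxy centre.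

**21 to 20, 19 and 18.** The C4=C5 bond is cut to a phosphonate and an aldehyde. A thirteen-membered ring has little transannular strain, so closure by olefination is reasonable. The demands are high dilution and the enoate geometry with the ester trans to C6. The α-alkoxy aldehyde is unmasked only at the last moment from a silyl-protected 2-hydroxyethyl ether.

**18 to 17.** The C3–C4 bond is cut. One alkylation brings in C4, C15 and phosphorus together, and it is placed after the hydride step that an ester would not survive. The demand is a C3 leaving group that has passed through all earlier steps, met by a primary chloride.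

**17 to 16 to 15.** The benzyl ethers and then the C11–C12 bond are cut, back to an alkenyl iodide. The C12 carbon enters with retention, which places it cis to C8 as the lactone requires.

**15 to 13.** The carbon–iodine bond at C11 and the C7–H bond are cut, back to an alkyne. A hydroxyl-directed trans-hydroalumination fixes the site of the metal (C11) and the geometry (C13 trans to C8) in one step. It demands a free propargylic hydroxyl at C8 and no ester in the molecule, which is why C8 is made by ketone reduction and the ester arrives late.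

**13 to 12 to 2 and 10.** The C8–H bond (asymmetric reduction) and the C7–C8 bond (acetylide acylation) are cut, giving two achiral fragments. Alkyne 2 comes from 1 by silylation.

**10 to 9, 8, 6 and 3.** Functional-group changes lead back to 6, in which the C1–C2 and C10–C14 bonds are cut. A syn-carbometalation of a terminal alkyne followed by epoxide opening sets the E geometry of C1=C10 and adds C2 and C3.

## Other disconnections considered

**Alternative 1:** The cut runs through both ring olefins at once. C1=C10 and C4=C5 are traced back to the σ-bonds C1–C4 and C5–C10 of a bicyclo[2.2.0]hexane fused to a six-membered ring (C5 to C10), which would come from a [2+2] photocycloaddition. In the forward direction, heating splits the two four-membered-ring bonds and releases the cyclodecadiene A1.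
- In its favour: the ring opens by strain release in a unimolecular step without high dilution, and both ring olefins appear together. The E/ring-cis pattern of this target is the natural outcome of a cis–anti–cis ring fusion, so olefin geometry does not depend on an olefination. On this point the alternative is the better plan.
- Against it here: A1 has an unsubstituted C11 methylene (C13 is absent) and carries C15 as a methyl ester beside the lactone. The end game would need an enolate methylenation and the reduction of a conjugated ester in the presence of a more electrophilic γ-lactone. The cycloreversion is formally forbidden and stepwise, at roughly 200 °C, where bond rotation can erode geometry and the 1,5-diene can undergo a Cope shift. The photocycloaddition must give one regio- and face-isomer next to C7 and C8.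
- Comparison: in structure it reaches the carbocycle in clearly fewer steps than the chosen plan, an advantage, but leaves more repair afterwards (C13, C15, acylation), so total length should be similar. In mechanism the chosen [2,3] shift is concerted, runs cold and sets C6 and C7 as the ring forms, whereas here all three stereocentres must be in place before a hot step and survive it.

**Alternative 2:** The cut is the C5–C6 bond. In the forward direction CrCl2 with catalytic NiCl2 turns a C5 alkenyl iodide into an alkenylchromium species that adds to a C6 formyl group on the preformed lactone, giving A2.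
- In its favour: the reaction type is well established and chemoselective, and the C4=C5 geometry is fixed in the open chain and retained. On olefin geometry it is the better plan, since nothing depends on an olefination ratio or on the integrity of a dienolate. The lactone ring is in place early.
- Against it here: a ten-membered ring is closed directly from a chain (high dilution, large excess of divalent chromium, transannular strain in the transition state). C6 is created by addition to an α-branched aldehyde with no built-in link to C7, so either epimer could result. The aldehyde is β-acyloxy-substituted (lactone oxygen on C8) and prone to epimerisation at C7 and to elimination. A2 lacks C13, so a lactone enolate methylenation is needed before the C6 acylation.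
- Comparison: in structure the same carbocycle is reached with the lactone earlier. In mechanism it carries less methodological risk than the chosen plan but more stereochemical risk at C6. In step economy the two are about equal by estimate, because what the preformed lactone saves is spent on methylenation and protecting-group changes.

**Alternative 3:** The cut is the ring bond C2–C3 in a retro-[3,3] sense, which reconnects C5 to C10. This leads back to a cyclohexane with a C10 tertiary carbinol bearing a vinyl group and a cis alkenyl group on C5. In the forward direction KH with 18-crown-6 forms the alkoxide, the oxy-Cope shift expands the ring, and PhNTf2 traps the enolate as the enol triflate A3; a methyl cross-coupling then installs C14.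
- In its favour: there is no macrocyclisation, the ring expansion is strongly accelerated and well precedented, and the C6/C7/C8 triad is assembled on a six-membered ring before the ten-membered ring exists. On stereocontrol of the triad it is the better plan. A3 already carries C13 and the C12 oxygen, so its end game is the equal of the chosen one.
- Against it here: the substrate has five substituted ring carbons including a tertiary carbinol, and would be long to make. The geometry of both new olefins depends on chair versus boat transition states. A potassium alkoxide next to silyl ethers invites silyl migration, and once the enolate equilibrates towards C9 the C8 oxygen can be eliminated. An extra coupling step is needed for C14.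
- Comparison: in structure it is carbocycle-first on a six-ring template against ether-macrocycle-first. In mechanism both are sigmatropic, a known [3,3] against a new [2,3] variant. In step economy it is probably longer than the chosen plan by the steps needed for the cyclohexanol, in exchange for a safer ring-forming step.

Key step: step 15

Remarks on the chemistry:
- Germacrane numbering (C1–C15) is used for every intermediate, whatever its systematic name.
- Compounds 1, 3, 26, Bu3SnCH2OH and the ruthenium catalyst are taken as purchased.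
- In 21 the C7=C11 bond is Z by the CIP rules although C13 and C8 are trans across it, so geometry is stated atom by atom where it matters.
- The sense of the asymmetric reduction in step 7 is assigned by analogy with aryl ketones.

## Route

Step 1
Reactants: 1 2-(prop-2-yn-1-yloxy)ethan-1-ol
Product: 2 tert-butyl[2-(prop-2-yn-1-yloxy)ethoxy]diphenylsilane
Conditions: TBDPSCl, imidazole, CH2Cl2, 0 °C → rt
Reagents that add atoms: tert-butyl(chloro)diphenylsilane, CC(C)(C)[Si](Cl)(c1ccccc1)c1ccccc1
Why: Silyl ether formation on a primary alcohol; the bulky silyl group should survive the acetylide, hydride, palladium and NaH steps and is removed by fluoride when the aldehyde is needed.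

Step 2
Reactants: 3 tert-butyl(but-3-yn-1-yloxy)dimethylsilane
Product: 6 (3E)-6-(tert-butyldimethylsilyloxy)-4-methylhex-3-en-1-ol, via alkenyldimethylalane 4 (not isolated), via lithium alkenylalanate 5 (not isolated)
Conditions: Me3Al, Cp2ZrCl2 (cat.), CH2Cl2, 0 °C → rt; evaporate; n-BuLi, hexane–THF, −78 → 0 °C; oxirane, 0 °C → rt
Reagents that add atoms: trimethylaluminium, C[Al](C)C; oxirane, C1CO1
Why: Zirconium-catalysed carboalumination (Negishi) adds methyl and aluminium syn across the terminal alkyne with methyl on the internal carbon, so the C1=C10 bond is formed E. The derived alanate opens oxirane with retention of the alkenyl geometry and adds C2 and C3.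

Step 3
Reactants: 6 (3E)-6-(tert-butyldimethylsilyloxy)-4-methylhex-3-en-1-ol
Product: 8 tert-butyl{[(3E)-6-chloro-3-methylhex-3-en-1-yl]oxy}dimethylsilane, via mesylate 7 (not isolated)
Conditions: MsCl, Et3N, CH2Cl2, 0 °C; then LiCl, DMF, 60 °C
Reagents that add atoms: lithium chloride, [Li+].[Cl-]
Why: Mesylation followed by SN2 displacement with chloride. The primary chloride should be inert to the acetylide, hydride and palladium steps that follow and is the latent electrophile for the C3–C4 bond.

Step 4
Reactants: 8 tert-butyl{[(3E)-6-chloro-3-methylhex-3-en-1-yl]oxy}dimethylsilane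
Product: 9 (3E)-6-chloro-3-methylhex-3-enoic acid
Conditions: CrO3, H2SO4, H2O, acetone, 0 °C
Reagents that add atoms: water, O
Why: Jones oxidation: the acidic medium cleaves the primary silyl ether and the liberated alcohol is oxidised through the aldehyde hydrate to the acid. The fast second oxidation leaves little time for the β,γ-olefin to move into conjugation.

Step 5
Reactants: 9 (3E)-6-chloro-3-methylhex-3-enoic acid
Product: 10 (3E)-6-chloro-N-methoxy-N,3-dimethylhex-3-enamide
Conditions: MeNH(OMe)·HCl, EDC·HCl, N-methylmorpholine, CH2Cl2, 0 °C → rt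
Reagents that add atoms: N,O-dimethylhydroxylamine hydrochloride, CNOC.Cl
Why: Carbodiimide amidation to the Weinreb amide, which stops the acetylide addition of step 6 at the ketone stage through a chelated tetrahedral intermediate; the weak base avoids conjugation of the olefin.

Step 6
Reactants: 2 tert-butyl[2-(prop-2-yn-1-yloxy)ethoxy]diphenylsilane; 10 (3E)-6-chloro-N-methoxy-N,3-dimethylhex-3-enamide
Product: 12 (6E)-1-[2-(tert-butyldiphenylsilyloxy)ethoxy]-9-chloro-6-methylnon-6-en-2-yn-4-one, via lithium acetylide 11 (not isolated)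
Conditions: 2, n-BuLi, THF, −78 °C; then 10, −78 → −20 °C; AcOH
Reagents that add atoms: none
Why: Weinreb ketone synthesis with a lithium acetylide forms the C7–C8 bond. At low temperature the acetylide should not displace the primary chloride, and the chelate collapses to the ynone only on work-up.

Step 7
Reactants: 12 (6E)-1-[2-(tert-butyldiphenylsilyloxy)ethoxy]-9-chloro-6-methylnon-6-en-2-yn-4-one
Product: 13 (4S,6E)-1-[2-(tert-butyldiphenylsilyloxy)ethoxy]-9-chloro-6-methylnon-6-en-2-yn-4-ol
Conditions: Ru[(S,S)-TsNCH(Ph)CH(Ph)NH](η6-p-cymene) (2 mol %), i-PrOH, rt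
Reagents that add atoms: none
Why: Noyori asymmetric transfer hydrogenation of an alkynyl ketone. The alkynyl group takes the place of the aryl group of aryl ketones in the catalyst pocket, so the (S,S)-ligand should give the (S)-carbinol, which is C8 of the target. The base-free conditions avoid enolisation at the doubly activated C9 methylene.

Step 8
Reactants: 13 (4S,6E)-1-[2-(tert-butyldiphenylsilyloxy)ethoxy]-9-chloro-6-methylnon-6-en-2-yn-4-ol
Product: 15 (2Z,4S,6E)-1-[2-(tert-butyldiphenylsilyloxy)ethoxy]-9-chloro-2-iodo-6-methylnona-2,6-dien-4-ol, via alkenylaluminate 14 (not isolated)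
Conditions: NaAlH2(OCH2CH2OMe)2, THF, 0 °C; then I2, THF, −78 → 0 °C
Reagents that add atoms: iodine, II
Why: Hydroxyl-directed trans-hydroalumination of a propargylic alcohol delivers hydride to C7 and aluminium to C11 within a five-membered alkoxyaluminate. Iodinolysis with retention gives the Z-iodoalkene in which C13 is trans to C8. At 0 °C the primary chloride and the propargylic ether should not be attacked.

Step 9
Reactants: 15 (2Z,4S,6E)-1-[2-(tert-butyldiphenylsilyloxy)ethoxy]-9-chloro-2-iodo-6-methylnona-2,6-dien-4-ol
Product: 16 (2E,4S,6E)-2-{[2-(tert-butyldiphenylsilyloxy)ethoxy]methyl}-9-chloro-6-methylnona-2,6-diene-1,4-diol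
Conditions: Bu3SnCH2OH, Pd(PPh3)4 (10 mol %), 1,4-dioxane, 90 °C
Reagents that add atoms: (tributylstannyl)methanol, CCCC[Sn](CCCC)(CCCC)CO
Why: Stille coupling with a hydroxymethylstannane replaces iodine by C12 with retention, so the C12 arm ends cis to C8 as the lactone later requires. Free hydroxyls and the alkyl chloride are tolerated by zerovalent palladium.

Step 10
Reactants: 16 (2E,4S,6E)-2-{[2-(tert-butyldiphenylsilyloxy)ethoxy]methyl}-9-chloro-6-methylnona-2,6-diene-1,4-diol
Product: 17 tert-butyl{2-[((2E,4S,6E)-9-chloro-4-[(4-methoxybenzyl)oxy]-2-{[(4-methoxybenzyl)oxy]methyl}-6-methylnona-2,6-dien-1-yl)oxy]ethoxy}diphenylsilane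
Conditions: NaH, 4-MeOC6H4CH2Cl, DMF, 0 °C → rt
Reagents that add atoms: 4-methoxybenzyl chloride, COc1ccc(CCl)cc1
Why: Williamson etherification of both hydroxyls. The same oxidatively removable group on O8 and O12 lets both lactone partners be released later in one step that leaves silyl ethers untouched.

Step 11
Reactants: 17 tert-butyl{2-[((2E,4S,6E)-9-chloro-4-[(4-methoxybenzyl)oxy]-2-{[(4-methoxybenzyl)oxy]methyl}-6-methylnona-2,6-dien-1-yl)oxy]ethoxy}diphenylsilane
Product: 18 ethyl (5E,8S,9E)-11-[2-(tert-butyldiphenylsilyloxy)ethoxy]-2-(diethoxyphosphoryl)-8-[(4-methoxybenzyl)oxy]-10-{[(4-methoxybenzyl)oxy]methyl}-6-methylundeca-5,9-dienoate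
Conditions: (EtO)2P(O)CH2CO2Et, NaH, NaI, DMF, 60 °C
Reagents that add atoms: triethyl phosphonoacetate, CCOC(=O)CP(=O)(OCC)OCC
Why: Alkylation of sodium phosphonoacetate by a primary halide (chloride exchanged in situ for iodide) forms the C3–C4 bond and brings in C4, C15 and phosphorus at once. The new C4 centre is uncontrolled and disappears in step 14.

Step 12
Reactants: 18 ethyl (5E,8S,9E)-11-[2-(tert-butyldiphenylsilyloxy)ethoxy]-2-(diethoxyphosphoryl)-8-[(4-methoxybenzyl)oxy]-10-{[(4-methoxybenzyl)oxy]methyl}-6-methylundeca-5,9-dienoate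
Product: 19 ethyl (5E,8S,9E)-2-(diethoxyphosphoryl)-11-(2-hydroxyethoxy)-8-[(4-methoxybenzyl)oxy]-10-{[(4-methoxybenzyl)oxy]methyl}-6-methylundeca-5,9-dienoate
Conditions: Bu4NF, AcOH, THF, 0 °C → rt
Reagents that add atoms: none
Why: Fluoride cleavage of the only silyl ether in the molecule, buffered with AcOH so that the acidic phosphonoacetate is not carried as its anion.

Step 13
Reactants: 19 ethyl (5E,8S,9E)-2-(diethoxyphosphoryl)-11-(2-hydroxyethoxy)-8-[(4-methoxybenzyl)oxy]-10-{[(4-methoxybenzyl)oxy]methyl}-6-methylundeca-5,9-dienoate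
Product: 20 ethyl (5E,8S,9E)-2-(diethoxyphosphoryl)-8-[(4-methoxybenzyl)oxy]-10-{[(4-methoxybenzyl)oxy]methyl}-6-methyl-11-(2-oxoethoxy)undeca-5,9-dienoate
Conditions: Dess–Martin periodinane, NaHCO3, CH2Cl2, 0 °C → rt
Reagents that add atoms: none
Why: Dess–Martin oxidation of a primary alcohol to the α-alkoxy aldehyde under buffered conditions; the crude aldehyde is used at once.

Step 14
Reactants: 20 ethyl (5E,8S,9E)-2-(diethoxyphosphoryl)-8-[(4-methoxybenzyl)oxy]-10-{[(4-methoxybenzyl)oxy]methyl}-6-methyl-11-(2-oxoethoxy)undeca-5,9-dienoate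
Product: 21 ethyl (3E,7E,10S,11Z)-10-[(4-methoxybenzyl)oxy]-12-{[(4-methoxybenzyl)oxy]methyl}-8-methyl-1-oxacyclotrideca-3,7,11-triene-4-carboxylate
Conditions: LiCl, DBU, MeCN, 1 mM (slow addition), rt
Reagents that add atoms: none
Why: Intramolecular Horner–Wadsworth–Emmons olefination under mild LiCl–amine conditions at high dilution closes the unstrained thirteen-membered ether. The stabilised α-substituted phosphonate should favour the enoate with the ester trans to C6, which is also the in-ring cis arrangement of C3 and C6.

Step 15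
Reactants: 21 ethyl (3E,7E,10S,11Z)-10-[(4-methoxybenzyl)oxy]-12-{[(4-methoxybenzyl)oxy]methyl}-8-methyl-1-oxacyclotrideca-3,7,11-triene-4-carboxylate
Product: 23 ethyl (1E,3R,4S,5S,7E)-3-hydroxy-5-[(4-methoxybenzyl)oxy]-4-{3-[(4-methoxybenzyl)oxy]prop-1-en-2-yl}-7-methylcyclodeca-1,7-diene-1-carboxylate, via lithium dienolate 22 (not isolated)
Conditions: LiN(i-Pr)2, THF, −78 → −30 °C; AcOH, −78 °C
Reagents that add atoms: none
Why: Proposed new method: the amide base removes a C6 hydrogen, the only one that is at once allylic, α to the ether oxygen and vinylogously α to the C15 ester, giving the cisoid lithium dienolate 22, whose γ-carbon C6 then bonds suprafacially to C7 of the C7=C11–C13 allyl unit while the O–C13 bond breaks, a six-electron [2,3]-sigmatropic shift through a five-membered envelope transition state (C6, O, C13, C11, C7). The closest known reaction types are the [2,3]-Wittig ring contraction of thirteen-membered diallylic and allyl propargyl ethers to ten-membered carbinols, the ester-enolate [2,3]-Wittig shift of α-allyloxy esters and the ester-dienolate [2,3]-Wittig shift of 2-alkoxycarbonyl allyl vinyl ethers; new here is that the migrating carbanion is the γ-terminus of an ester dienolate. The ten-membered carbocycle closes by transannular C6–C7 bonding inside the thirteen-membered ether, with the oxygen leaving the ring (contraction by three atoms, no high dilution needed). C7 is controlled by C8: allylic 1,3-strain with the C12 arm holds H8 in the olefin plane, and C6 should add anti to the C8–O bond, on the face where the C9 tether lies. C6 is controlled relative to C7 by the olefin geometry (C13 trans to C8) and an exo placement of the C5 alkenyl substituent on the envelope, which gives the anti relationship (C6–O and the C11 branch trans on the ring) seen with related E-allylic ethers. The step needs metalation at C6 and not at C13 (secured by the ester), [2,3] over [1,2] shift and over the [3,3] shift of the dienolate enol ether (favoured by low temperature), and retention of the in-ring cis C4=C5 bond (the cisoid dienolate is held by the ring). Quenching cold with AcOH prevents an anionic oxy-Cope shift of the 1,5-diene alkoxide.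

Step 16
Reactants: 23 ethyl (1E,3R,4S,5S,7E)-3-hydroxy-5-[(4-methoxybenzyl)oxy]-4-{3-[(4-methoxybenzyl)oxy]prop-1-en-2-yl}-7-methylcyclodeca-1,7-diene-1-carboxylate
Product: 24 (1R,2E,6E,9S,10S)-3-(hydroxymethyl)-9-[(4-methoxybenzyl)oxy]-10-{3-[(4-methoxybenzyl)oxy]prop-1-en-2-yl}-7-methylcyclodeca-2,6-dien-1-ol
Conditions: i-Bu2AlH, CH2Cl2, −78 → −40 °C
Reagents that add atoms: none
Why: 1,2-Reduction of the conjugated ester by an aluminium hydride gives the C15 allylic alcohol; the benzyl-type ethers and the isolated olefins are inert.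

Step 17
Reactants: 24 (1R,2E,6E,9S,10S)-3-(hydroxymethyl)-9-[(4-methoxybenzyl)oxy]-10-{3-[(4-methoxybenzyl)oxy]prop-1-en-2-yl}-7-methylcyclodeca-2,6-dien-1-ol
Product: 25 (1R,2E,6E,9S,10S)-3-{[(tert-butyldimethylsilyl)oxy]methyl}-9-[(4-methoxybenzyl)oxy]-10-{3-[(4-methoxybenzyl)oxy]prop-1-en-2-yl}-7-methylcyclodeca-2,6-dien-1-ol
Conditions: TBSCl, imidazole, CH2Cl2, −20 °C
Reagents that add atoms: tert-butyl(chloro)dimethylsilane, CC(C)(C)[Si](C)(C)Cl
Why: Selective silylation: the primary allylic hydroxyl at C15 reacts much faster than the hindered secondary C6 hydroxyl.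

Step 18
Reactants: 26 (tert-butyldimethylsilyloxy)acetaldehyde
Product: 27 ethyl (2E)-4-(tert-butyldimethylsilyloxy)-2-methylbut-2-enoate
Conditions: Ph3P=C(CH3)CO2Et, CH2Cl2, rt
Reagents that add atoms: ethyl 2-(triphenylphosphoranylidene)propanoate, CCOC(=O)C(C)=P(c1ccccc1)(c1ccccc1)c1ccccc1
Why: Wittig olefination with a stabilised α-branched ylide gives the E-trisubstituted enoate, with the ester trans to the silyloxymethyl group.

Step 19
Reactants: 27 ethyl (2E)-4-(tert-butyldimethylsilyloxy)-2-methylbut-2-enoate
Product: 28 (2E)-4-(tert-butyldimethylsilyloxy)-2-methylbut-2-enoic acid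
Conditions: LiOH, THF–MeOH–H2O, rt; then dilute aq. HCl to pH 4, 0 °C
Reagents that add atoms: lithium hydroxide, [Li+].[OH-]
Why: Saponification of the ethyl ester; the primary silyl ether should survive mild hydroxide and a brief cold acidification.

Step 20
Reactants: 25 (1R,2E,6E,9S,10S)-3-{[(tert-butyldimethylsilyl)oxy]methyl}-9-[(4-methoxybenzyl)oxy]-10-{3-[(4-methoxybenzyl)oxy]prop-1-en-2-yl}-7-methylcyclodeca-2,6-dien-1-ol; 28 (2E)-4-(tert-butyldimethylsilyloxy)-2-methylbut-2-enoic acid
Product: 30 (1R,2E,6E,9S,10R)-3-{[(tert-butyldimethylsilyl)oxy]methyl}-9-[(4-methoxybenzyl)oxy]-10-{3-[(4-methoxybenzyl)oxy]prop-1-en-2-yl}-7-methylcyclodeca-2,6-dien-1-yl (2E)-4-(tert-butyldimethylsilyloxy)-2-methylbut-2-enoate, via mixed anhydride 29 (not isolated)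
Conditions: 28, 2,4,6-Cl3C6H2COCl, Et3N, toluene, rt; then 25, DMAP, toluene, rt → 40 °C
Reagents that add atoms: none
Why: Yamaguchi esterification: the mixed anhydride acylates the hindered secondary allylic alcohol under DMAP catalysis with no change at C6. The E-enoate is the more stable isomer and should not scramble; the change of the C10 descriptor from S to R is a CIP priority effect only.

Step 21
Reactants: 30 (1R,2E,6E,9S,10R)-3-{[(tert-butyldimethylsilyl)oxy]methyl}-9-[(4-methoxybenzyl)oxy]-10-{3-[(4-methoxybenzyl)oxy]prop-1-en-2-yl}-7-methylcyclodeca-2,6-dien-1-yl (2E)-4-(tert-butyldimethylsilyloxy)-2-methylbut-2-enoate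
Product: 31 (1R,2E,6E,9S,10R)-3-{[(tert-butyldimethylsilyl)oxy]methyl}-9-hydroxy-10-(3-hydroxyprop-1-en-2-yl)-7-methylcyclodeca-2,6-dien-1-yl (2E)-4-(tert-butyldimethylsilyloxy)-2-methylbut-2-enoate
Conditions: DDQ, CH2Cl2–pH 7 buffer, 0 °C → rt
Reagents that add atoms: none
Why: Oxidative cleavage of both 4-methoxybenzyl ethers by DDQ (benzylic hydride abstraction, then hydrolysis of the oxocarbenium ion) in buffered wet solvent leaves silyl ethers, esters and olefins intact.

Step 22
Reactants: 31 (1R,2E,6E,9S,10R)-3-{[(tert-butyldimethylsilyl)oxy]methyl}-9-hydroxy-10-(3-hydroxyprop-1-en-2-yl)-7-methylcyclodeca-2,6-dien-1-yl (2E)-4-(tert-butyldimethylsilyloxy)-2-methylbut-2-enoate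
Product: 34 (3aR,4R,5E,9E,11aS)-6-{[(tert-butyldimethylsilyl)oxy]methyl}-10-methyl-3-methylidene-2-oxo-2,3,3a,4,7,8,11,11a-octahydrocyclodeca[b]furan-4-yl (2E)-4-(tert-butyldimethylsilyloxy)-2-methylbut-2-enoate, via enal 32 (not isolated), via lactol 33 (not isolated)
Conditions: MnO2 (excess), CH2Cl2, rt
Reagents that add atoms: none
Why: MnO2 oxidises only the free primary allylic alcohol at C12; the enal is trapped by the C8 hydroxyl as a lactol, which is oxidised further to the lactone (oxidative lactonisation of a 2-methylene-1,4-diol). The trans ring fusion follows from the C7 and C8 configurations already present.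

Step 23
Reactants: 34 (3aR,4R,5E,9E,11aS)-6-{[(tert-butyldimethylsilyl)oxy]methyl}-10-methyl-3-methylidene-2-oxo-2,3,3a,4,7,8,11,11a-octahydrocyclodeca[b]furan-4-yl (2E)-4-(tert-butyldimethylsilyloxy)-2-methylbut-2-enoate
Product: 35 (3aR,4R,5E,9E,11aS)-6-(hydroxymethyl)-10-methyl-3-methylidene-2-oxo-2,3,3a,4,7,8,11,11a-octahydrocyclodeca[b]furan-4-yl (2E)-4-hydroxy-2-methylbut-2-enoate
Conditions: HF·pyridine, pyridine, THF, 0 °C → rt
Reagents that add atoms: none
Why: Buffered HF·pyridine cleaves both primary silyl ethers without a basic fluoride source that could add to the α-methylene lactone or move the acyl group.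

## Compound list

1 | 2-(prop-2-yn-1-yloxy)ethan-1-ol | C#CCOCCO | starting material
2 | tert-butyl[2-(prop-2-yn-1-yloxy)ethoxy]diphenylsilane | C#CCOCCO[Si](c1ccccc1)(c1ccccc1)C(C)(C)C | intermediate
3 | tert-butyl(but-3-yn-1-yloxy)dimethylsilane | C#CCCO[Si](C)(C)C(C)(C)C | starting material
4 | [(1E)-4-(tert-butyldimethylsilyloxy)-2-methylbut-1-en-1-yl]dimethylalane | C[Al](C)/C=C(\C)CCO[Si](C)(C)C(C)(C)C | intermediate
5 | lithium butyl[(1E)-4-(tert-butyldimethylsilyloxy)-2-methylbut-1-en-1-yl]dimethylaluminate | [Li+].CCCC[Al-](C)(C)/C=C(\C)CCO[Si](C)(C)C(C)(C)C | intermediate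
6 | (3E)-6-(tert-butyldimethylsilyloxy)-4-methylhex-3-en-1-ol | OCC/C=C(\C)CCO[Si](C)(C)C(C)(C)C | intermediate
7 | (3E)-6-(tert-butyldimethylsilyloxy)-4-methylhex-3-en-1-yl methanesulfonate | CS(=O)(=O)OCC/C=C(\C)CCO[Si](C)(C)C(C)(C)C | intermediate
8 | tert-butyl{[(3E)-6-chloro-3-methylhex-3-en-1-yl]oxy}dimethylsilane | ClCC/C=C(\C)CCO[Si](C)(C)C(C)(C)C | intermediate
9 | (3E)-6-chloro-3-methylhex-3-enoic acid | ClCC/C=C(\C)CC(=O)O | intermediate
10 | (3E)-6-chloro-N-methoxy-N,3-dimethylhex-3-enamide | ClCC/C=C(\C)CC(=O)N(C)OC | intermediate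
11 | lithium 3-[2-(tert-butyldiphenylsilyloxy)ethoxy]prop-1-yn-1-ide | [Li]C#CCOCCO[Si](c1ccccc1)(c1ccccc1)C(C)(C)C | intermediate
12 | (6E)-1-[2-(tert-butyldiphenylsilyloxy)ethoxy]-9-chloro-6-methylnon-6-en-2-yn-4-one | ClCC/C=C(\C)CC(=O)C#CCOCCO[Si](c1ccccc1)(c1ccccc1)C(C)(C)C | intermediate
13 | (4S,6E)-1-[2-(tert-butyldiphenylsilyloxy)ethoxy]-9-chloro-6-methylnon-6-en-2-yn-4-ol | CC(C)(C)[Si](OCCOCC#C[C@@H](O)C/C(C)=C/CCCl)(c1ccccc1)c1ccccc1 | intermediate
14 | sodium (5S)-3-{[2-(tert-butyldiphenylsilyloxy)ethoxy]methyl}-5-[(2E)-5-chloro-2-methylpent-2-en-1-yl]-2,2-bis(2-methoxyethoxy)-2,5-dihydro-1,2-oxaluminol-2-uide (five-membered ring O8–Al–C11) | [Na+].COCCO[Al-]1(OCCOC)O[C@@H](C/C(C)=C/CCCl)C=C1COCCO[Si](c1ccccc1)(c1ccccc1)C(C)(C)C | intermediate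
15 | (2Z,4S,6E)-1-[2-(tert-butyldiphenylsilyloxy)ethoxy]-9-chloro-2-iodo-6-methylnona-2,6-dien-4-ol | CC(C)(C)[Si](OCCOC/C(I)=C/[C@@H](O)C/C(C)=C/CCCl)(c1ccccc1)c1ccccc1 | intermediate
16 | (2E,4S,6E)-2-{[2-(tert-butyldiphenylsilyloxy)ethoxy]methyl}-9-chloro-6-methylnona-2,6-diene-1,4-diol | CC(C)(C)[Si](OCCOC/C(CO)=C/[C@@H](O)C/C(C)=C/CCCl)(c1ccccc1)c1ccccc1 | intermediate
17 | tert-butyl{2-[((2E,4S,6E)-9-chloro-4-[(4-methoxybenzyl)oxy]-2-{[(4-methoxybenzyl)oxy]methyl}-6-methylnona-2,6-dien-1-yl)oxy]ethoxy}diphenylsilane | CC(C)(C)[Si](OCCOC/C(COCc1ccc(OC)cc1)=C/[C@@H](OCc1ccc(OC)cc1)C/C(C)=C/CCCl)(c1ccccc1)c1ccccc1 | intermediate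
18 | ethyl (5E,8S,9E)-11-[2-(tert-butyldiphenylsilyloxy)ethoxy]-2-(diethoxyphosphoryl)-8-[(4-methoxybenzyl)oxy]-10-{[(4-methoxybenzyl)oxy]methyl}-6-methylundeca-5,9-dienoate (both C2 epimers) | CC(C)(C)[Si](OCCOC/C(COCc1ccc(OC)cc1)=C/[C@@H](OCc1ccc(OC)cc1)C/C(C)=C/CCC(C(=O)OCC)P(=O)(OCC)OCC)(c1ccccc1)c1ccccc1 | intermediate
19 | ethyl (5E,8S,9E)-2-(diethoxyphosphoryl)-11-(2-hydroxyethoxy)-8-[(4-methoxybenzyl)oxy]-10-{[(4-methoxybenzyl)oxy]methyl}-6-methylundeca-5,9-dienoate | OCCOC/C(COCc1ccc(OC)cc1)=C/[C@@H](OCc1ccc(OC)cc1)C/C(C)=C/CCC(C(=O)OCC)P(=O)(OCC)OCC | intermediate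
20 | ethyl (5E,8S,9E)-2-(diethoxyphosphoryl)-8-[(4-methoxybenzyl)oxy]-10-{[(4-methoxybenzyl)oxy]methyl}-6-methyl-11-(2-oxoethoxy)undeca-5,9-dienoate | O=CCOC/C(COCc1ccc(OC)cc1)=C/[C@@H](OCc1ccc(OC)cc1)C/C(C)=C/CCC(C(=O)OCC)P(=O)(OCC)OCC | intermediate
21 | ethyl (3E,7E,10S,11Z)-10-[(4-methoxybenzyl)oxy]-12-{[(4-methoxybenzyl)oxy]methyl}-8-methyl-1-oxacyclotrideca-3,7,11-triene-4-carboxylate | O1C/C(COCc2ccc(OC)cc2)=C/[C@@H](OCc2ccc(OC)cc2)C/C(C)=C/CC/C(C(=O)OCC)=C\C1 | intermediate
22 | lithium dienolate of 21 (O-lithio ketene acetal at C15 conjugated with the C5=C6 enol ether) | O1C/C(COCc2ccc(OC)cc2)=C/[C@@H](OCc2ccc(OC)cc2)C/C(C)=C/CCC(=C(O[Li])OCC)C=C1 | intermediate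
23 | ethyl (1E,3R,4S,5S,7E)-3-hydroxy-5-[(4-methoxybenzyl)oxy]-4-{3-[(4-methoxybenzyl)oxy]prop-1-en-2-yl}-7-methylcyclodeca-1,7-diene-1-carboxylate | C=C(COCc1ccc(OC)cc1)[C@@H]1[C@@H](OCc2ccc(OC)cc2)C/C(C)=C/CC/C(C(=O)OCC)=C\[C@H]1O | intermediate
24 | (1R,2E,6E,9S,10S)-3-(hydroxymethyl)-9-[(4-methoxybenzyl)oxy]-10-{3-[(4-methoxybenzyl)oxy]prop-1-en-2-yl}-7-methylcyclodeca-2,6-dien-1-ol | C=C(COCc1ccc(OC)cc1)[C@@H]1[C@@H](OCc2ccc(OC)cc2)C/C(C)=C/CC/C(CO)=C\[C@H]1O | intermediate
25 | (1R,2E,6E,9S,10S)-3-{[(tert-butyldimethylsilyl)oxy]methyl}-9-[(4-methoxybenzyl)oxy]-10-{3-[(4-methoxybenzyl)oxy]prop-1-en-2-yl}-7-methylcyclodeca-2,6-dien-1-ol | C=C(COCc1ccc(OC)cc1)[C@@H]1[C@@H](OCc2ccc(OC)cc2)C/C(C)=C/CC/C(CO[Si](C)(C)C(C)(C)C)=C\[C@H]1O | intermediate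
26 | (tert-butyldimethylsilyloxy)acetaldehyde | O=CCO[Si](C)(C)C(C)(C)C | starting material
27 | ethyl (2E)-4-(tert-butyldimethylsilyloxy)-2-methylbut-2-enoate | CCOC(=O)/C(C)=C/CO[Si](C)(C)C(C)(C)C | intermediate
28 | (2E)-4-(tert-butyldimethylsilyloxy)-2-methylbut-2-enoic acid | OC(=O)/C(C)=C/CO[Si](C)(C)C(C)(C)C | intermediate
29 | (2E)-4-(tert-butyldimethylsilyloxy)-2-methylbut-2-enoic 2,4,6-trichlorobenzoic anhydride | O=C(OC(=O)/C(C)=C/CO[Si](C)(C)C(C)(C)C)c1c(Cl)cc(Cl)cc1Cl | intermediate
30 | (1R,2E,6E,9S,10R)-3-{[(tert-butyldimethylsilyl)oxy]methyl}-9-[(4-methoxybenzyl)oxy]-10-{3-[(4-methoxybenzyl)oxy]prop-1-en-2-yl}-7-methylcyclodeca-2,6-dien-1-yl (2E)-4-(tert-butyldimethylsilyloxy)-2-methylbut-2-enoate | C=C(COCc1ccc(OC)cc1)[C@@H]1[C@@H](OCc2ccc(OC)cc2)C/C(C)=C/CC/C(CO[Si](C)(C)C(C)(C)C)=C\[C@H]1OC(=O)/C(C)=C/CO[Si](C)(C)C(C)(C)C | intermediate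
31 | (1R,2E,6E,9S,10R)-3-{[(tert-butyldimethylsilyl)oxy]methyl}-9-hydroxy-10-(3-hydroxyprop-1-en-2-yl)-7-methylcyclodeca-2,6-dien-1-yl (2E)-4-(tert-butyldimethylsilyloxy)-2-methylbut-2-enoate | C=C(CO)[C@@H]1[C@@H](O)C/C(C)=C/CC/C(CO[Si](C)(C)C(C)(C)C)=C\[C@H]1OC(=O)/C(C)=C/CO[Si](C)(C)C(C)(C)C | intermediate
32 | (1R,2E,6E,9S,10R)-3-{[(tert-butyldimethylsilyl)oxy]methyl}-9-hydroxy-7-methyl-10-(3-oxoprop-1-en-2-yl)cyclodeca-2,6-dien-1-yl (2E)-4-(tert-butyldimethylsilyloxy)-2-methylbut-2-enoate | C=C(C=O)[C@@H]1[C@@H](O)C/C(C)=C/CC/C(CO[Si](C)(C)C(C)(C)C)=C\[C@H]1OC(=O)/C(C)=C/CO[Si](C)(C)C(C)(C)C | intermediate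
33 | (3aR,4R,5E,9E,11aS)-6-{[(tert-butyldimethylsilyl)oxy]methyl}-2-hydroxy-10-methyl-3-methylidene-2,3,3a,4,7,8,11,11a-octahydrocyclodeca[b]furan-4-yl (2E)-4-(tert-butyldimethylsilyloxy)-2-methylbut-2-enoate (both C2 epimers) | C=C1C(O)O[C@H]2C/C(C)=C/CC/C(CO[Si](C)(C)C(C)(C)C)=C\[C@@H](OC(=O)/C(C)=C/CO[Si](C)(C)C(C)(C)C)[C@H]12 | intermediate
34 | (3aR,4R,5E,9E,11aS)-6-{[(tert-butyldimethylsilyl)oxy]methyl}-10-methyl-3-methylidene-2-oxo-2,3,3a,4,7,8,11,11a-octahydrocyclodeca[b]furan-4-yl (2E)-4-(tert-butyldimethylsilyloxy)-2-methylbut-2-enoate | C=C1C(=O)O[C@H]2C/C(C)=C/CC/C(CO[Si](C)(C)C(C)(C)C)=C\[C@@H](OC(=O)/C(C)=C/CO[Si](C)(C)C(C)(C)C)[C@H]12 | intermediate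
35 | (3aR,4R,5E,9E,11aS)-6-(hydroxymethyl)-10-methyl-3-methylidene-2-oxo-2,3,3a,4,7,8,11,11a-octahydrocyclodeca[b]furan-4-yl (2E)-4-hydroxy-2-methylbut-2-enoate | C=C1C(=O)O[C@H]2C/C(C)=C/CC/C(CO)=C\[C@@H](OC(=O)/C(C)=C/CO)[C@H]12 | target

## Step count and weak points

Total step count: 23. Longest linear sequence: 20 steps (steps 2 to 17 and 20 to 23, from 3). Step 1 and steps 18 and 19 prepare the two side fragments.

**Step 15 (the proposed new method).**
- What may go wrong: the charge of the dienolate sits mainly on oxygen and C4, so bond formation from C6 may be slow. On warming, the dienolate may instead undergo the [3,3] shift of its allyl vinyl ether unit (bonding C5 to C7) or be reprotonated at C4 to a deconjugated enol ether. Facial selection at C7 rests on the single alkoxy centre at C8 and may be poor.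
- Fallback: from 21, reduction with i-Bu2AlH would give the macrocyclic allylic alcohol F1, and TBSCl with imidazole its silyl ether F2. Treating this plain diallylic ether with n-BuLi in THF at −78 °C is the known [2,3]-Wittig ring contraction of thirteen-membered diallylic ethers. Metalation is expected at C6 (the CH2 bound to the CH= terminus) rather than at C13 (bound to the fully substituted C11), which gives 25 directly; the route is rejoined there and steps 16 and 17 fall away. The price is that the site of metalation is no longer guaranteed by an activating group and that an alkyllithium meets two 4-methoxybenzyl ethers, which is why this is the reserve and not the first choice.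

**Step 14.**
- What may go wrong: intermolecular olefination may compete with ring closure, and E-selectivity may be incomplete, because an α-branched phosphonate is only moderately selective and a thirteen-membered ring biases the enoate geometry little.
- Fallback: from 19, aqueous formaldehyde with K2CO3 would convert the phosphonoacetate into the α-methylene ester F3. Dess–Martin oxidation would give the aldehyde F4, and methylenation with Zn/CH2Br2/TiCl4 the allyl ether F5. Ring-closing metathesis with a second-generation Hoveyda–Grubbs catalyst in hot toluene at high dilution would then form the C4=C5 bond under thermodynamic control and return to 21.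

**Step 9.**
- What may go wrong: transfer of the sp3 hydroxymethyl group to a hindered internal alkenylpalladium intermediate is slow, so protodeiodination or butyl transfer may compete.
- Fallback: from 15, carbonylative lactonisation with PdCl2(PPh3)2, CO (1 atm) and K2CO3 in THF would give the butenolide F6 (C12 enters as the lactone carbonyl, bonded to O8). Excess i-Bu2AlH would then reduce it to the E-enediol 16, where the route is rejoined.

**Step 22.**
- What may go wrong: the oxidation may stall at the lactol, and in a long heterogeneous reaction the acyl group may migrate from O6 to the free O8.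
- Fallback: from 31, a short MnO2 treatment would be stopped at the mixture of 32 and 33. NaClO2 with NaH2PO4 and 2-methyl-2-butene would oxidise it to the hydroxy acid F7, and carbodiimide lactonisation (EDC·HCl, DMAP) would close the ring to 34.

## Further compounds

F1 | step 15 | [(3E,7E,10S,11Z)-10-[(4-methoxybenzyl)oxy]-12-{[(4-methoxybenzyl)oxy]methyl}-8-methyl-1-oxacyclotrideca-3,7,11-trien-4-yl]methanol | O1C/C(COCc2ccc(OC)cc2)=C/[C@@H](OCc2ccc(OC)cc2)C/C(C)=C/CC/C(CO)=C\C1
F2 | step 15 | tert-butyl{[(3E,7E,10S,11Z)-10-[(4-methoxybenzyl)oxy]-12-{[(4-methoxybenzyl)oxy]methyl}-8-methyl-1-oxacyclotrideca-3,7,11-trien-4-yl]methoxy}dimethylsilane | O1C/C(COCc2ccc(OC)cc2)=C/[C@@H](OCc2ccc(OC)cc2)C/C(C)=C/CC/C(CO[Si](C)(C)C(C)(C)C)=C\C1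
F3 | step 14 | ethyl (5E,8S,9E)-11-(2-hydroxyethoxy)-8-[(4-methoxybenzyl)oxy]-10-{[(4-methoxybenzyl)oxy]methyl}-6-methyl-2-methylideneundeca-5,9-dienoate | OCCOC/C(COCc1ccc(OC)cc1)=C/[C@@H](OCc1ccc(OC)cc1)C/C(C)=C/CCC(=C)C(=O)OCC
F4 | step 14 | ethyl (5E,8S,9E)-8-[(4-methoxybenzyl)oxy]-10-{[(4-methoxybenzyl)oxy]methyl}-6-methyl-2-methylidene-11-(2-oxoethoxy)undeca-5,9-dienoate | O=CCOC/C(COCc1ccc(OC)cc1)=C/[C@@H](OCc1ccc(OC)cc1)C/C(C)=C/CCC(=C)C(=O)OCC
F5 | step 14 | ethyl (5E,8S,9Z)-8-[(4-methoxybenzyl)oxy]-10-{[(4-methoxybenzyl)oxy]methyl}-6-methyl-2-methylidene-11-(prop-2-en-1-yloxy)undeca-5,9-dienoate | C=CCOC/C(COCc1ccc(OC)cc1)=C/[C@@H](OCc1ccc(OC)cc1)C/C(C)=C/CCC(=C)C(=O)OCC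
F6 | step 9 | (5S)-3-{[2-(tert-butyldiphenylsilyloxy)ethoxy]methyl}-5-[(2E)-5-chloro-2-methylpent-2-en-1-yl]furan-2(5H)-one | O=C1O[C@@H](C/C(C)=C/CCCl)C=C1COCCO[Si](c1ccccc1)(c1ccccc1)C(C)(C)C
F7 | step 22 | 2-[(1R,2R,3E,7E,10S)-4-{[(tert-butyldimethylsilyl)oxy]methyl}-2-{[(2E)-4-(tert-butyldimethylsilyloxy)-2-methylbut-2-enoyl]oxy}-10-hydroxy-8-methylcyclodeca-3,7-dien-1-yl]prop-2-enoic acid | C=C(C(=O)O)[C@@H]1[C@@H](O)C/C(C)=C/CC/C(CO[Si](C)(C)C(C)(C)C)=C\[C@H]1OC(=O)/C(C)=C/CO[Si](C)(C)C(C)(C)C
A1 | alternative 1 | methyl (3aR,4R,5E,9E,11aS)-10-methyl-2-oxo-4-[(triethylsilyl)oxy]-2,3,3a,4,7,8,11,11a-octahydrocyclodeca[b]furan-6-carboxylate | C1C(=O)O[C@H]2C/C(C)=C/CC/C(C(=O)OC)=C\[C@@H](O[Si](CC)(CC)CC)[C@H]12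
A2 | alternative 2 | (3aS,4R,5E,9E,11aS)-6-{[(tert-butyldimethylsilyl)oxy]methyl}-4-hydroxy-10-methyl-3a,4,7,8,11,11a-hexahydrocyclodeca[b]furan-2(3H)-one | C1C(=O)O[C@H]2C/C(C)=C/CC/C(CO[Si](C)(C)C(C)(C)C)=C\[C@@H](O)[C@H]12
A3 | alternative 3 | (1Z,5E,7R,8S,9S)-9-[(tert-butyldimethylsilyl)oxy]-8-{3-[(tert-butyldimethylsilyl)oxy]prop-1-en-2-yl}-7-[(4-methoxybenzyl)oxy]-5-{[(triisopropylsilyl)oxy]methyl}cyclodeca-1,5-dien-1-yl trifluoromethanesulfonate | FC(F)(F)S(=O)(=O)O\C1=C/CC/C(CO[Si](C(C)C)(C(C)C)C(C)C)=C\[C@@H](OCc2ccc(OC)cc2)[C@H](C(=C)CO[Si](C)(C)C(C)(C)C)[C@@H](O[Si](C)(C)C(C)(C)C)C1
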